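**Retrosynthetic overview**
- Both arenes are bought. The aryl–acyl bond is cut to 4-methoxyresorcinol 1 and 4-methoxyphenylacetic acid 2, which give deoxybenzoin 3, the ring-opened isoflavone skeleton.
- The C3–CH2 bond of ring A is cut to a dimethylallyl cation from 2-methylbut-3-en-2-ol 4 (a DMAPP surrogate), giving 3-prenyl deoxybenzoin 5. The acyl and OMe groups block the other nucleophilic sites.
- The pyran is the only ring formed. Its O–CMe2 bond is cut to the vinylogous o-quinone methide 6, made from 5 by hydride abstraction as in the enzymatic dehydrogenation. Oxa-6π closure then gives chromene 7.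
- The ArCH2 of 7 is oxidised in the same flask to dielsianone 8. The order is aryl ketone, then C-prenylation, then oxidative pyran closure, then late oxidation to the benzil, with no protecting groups.

Assumption: the SMILES contains no stereocentre, and its only non-aromatic C=C lies in a six-membered ring and is necessarily cis. Dielsianone is therefore achiral and no enantiocontrol is needed.

**Step 1**
Reactants: 1 4-methoxyresorcinol; 2 4-methoxyphenylacetic acid
Product: 3 1-(2,4-dihydroxy-5-methoxyphenyl)-2-(4-methoxyphenyl)ethan-1-one (deoxybenzoin)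
Conditions: BF3·OEt2 (neat, as solvent), 85 °C, 2 h; then aq. NaOAc, 0 °C
Reagents that add atoms: none
Why: Friedel–Crafts (Nencki-type) acylation with the BF3-activated acid, the standard deoxybenzoin synthesis, attacks C6 of 1, which is para to one OH, ortho to the other and not squeezed between two oxygens, and the chelated o-hydroxyaryl ketone resists a second acylation; no stereocentre is formed.

**Step 2**
Reactants: 3 deoxybenzoin; 4 2-methylbut-3-en-2-ol
Product: 5 1-[2,4-dihydroxy-5-methoxy-3-(3-methylbut-2-en-1-yl)phenyl]-2-(4-methoxyphenyl)ethan-1-one (3-prenyl deoxybenzoin)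
Conditions: 4 (1.3 equiv, slow addition), BF3·OEt2 (0.5 equiv), dry 1,4-dioxane, 25 °C, 3 h; recovered 3 is recycled
Reagents that add atoms: none
Why: In this biomimetic Friedel–Crafts prenylation BF3 ionises the tertiary allylic alcohol to the dimethylallyl cation (the species a prenyltransferase makes from DMAPP), which is captured at its primary end by C3 of ring A, the only carbon flanked by two OH groups since C1 and C5 are substituted and C6 is deactivated, while the methyl ethers and the ketone CH2 are inert at 25 °C; no stereocentre is formed.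

**Step 3**
Reactants: 5 3-prenyl deoxybenzoin
Product: 8 dielsianone, via o-quinone methide 6 (not isolated), via chromene deoxybenzoin 7 (not isolated)
Conditions: DDQ (1.05 equiv), dry 1,4-dioxane, 80 °C, 2 h; then SeO2 (1.5 equiv), H2O (5 vol %), 100 °C, 8 h, same flask; filter through Celite, wash with aq. NaHCO3
Reagents that add atoms: selenium dioxide SeO2, O=[Se]=O
Why: DDQ abstracts hydride from the doubly activated benzylic–allylic CH2 (dehydrogenative cyclisation of an o-prenylphenol), the free 4-OH rather than the ketone-chelated 2-OH loses its proton to give (Z)-6, oxa-6π electrocyclisation re-aromatises ring A to 7, and because 7 has no allylic C–H (C2 is quaternary) the SeO2 added next can only perform a Riley oxidation of the enolisable ArCH2C=O to the 1,2-diketone, so both reaction types are known, only their back-to-back use in the shared solvent on the unprotected substrate is untested, stray DDQ oxidation at that CH2 would be productive, and no stereocentre is formed.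

**Compound list**
1 | 4-methoxyresorcinol (4-methoxybenzene-1,3-diol) | COc1ccc(O)cc1O | starting material
2 | 4-methoxyphenylacetic acid | COc1ccc(CC(=O)O)cc1 | starting material
3 | 1-(2,4-dihydroxy-5-methoxyphenyl)-2-(4-methoxyphenyl)ethan-1-one | COc1ccc(CC(=O)c2cc(OC)c(O)cc2O)cc1 | intermediate
4 | 2-methylbut-3-en-2-ol | CC(C)(O)C=C | starting material
5 | 1-[2,4-dihydroxy-5-methoxy-3-(3-methylbut-2-en-1-yl)phenyl]-2-(4-methoxyphenyl)ethan-1-one | COc1ccc(CC(=O)c2cc(OC)c(O)c(CC=C(C)C)c2O)cc1 | intermediate
6 | (6Z)-5-hydroxy-2-methoxy-4-[(4-methoxyphenyl)acetyl]-6-(3-methylbut-2-en-1-ylidene)cyclohexa-2,4-dien-1-one | COc1ccc(CC(=O)C2=C(O)/C(=C/C=C(C)C)C(=O)C(OC)=C2)cc1 | intermediate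
7 | 1-(5-hydroxy-8-methoxy-2,2-dimethyl-2H-chromen-6-yl)-2-(4-methoxyphenyl)ethan-1-one | COc1ccc(CC(=O)c2cc(OC)c3c(c2O)C=CC(C)(C)O3)cc1 | intermediate
8 | dielsianone, 1-(5-hydroxy-8-methoxy-2,2-dimethyl-2H-chromen-6-yl)-2-(4-methoxyphenyl)ethane-1,2-dione (achiral) | COc1ccc(C(=O)C(=O)c2cc(OC)c3c(c2O)C=CC(C)(C)O3)cc1 | target

**Totals**
Total step count: 3 (three flasks, no protecting groups). Longest linear sequence: 3.

**Steps most likely to fail**

Highest risk, step 2. C3 is hindered and the ring carries an acyl group. Cationic prenylations of this kind often give only 25–40 %, and acid can close 5 to the chroman.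
- The fallback brings in the C5 unit at the aldehyde oxidation level. It sets out from 3 and comes back to the route at 7.
- Compound 3 is stirred with 3-methylbut-2-enal and Ca(OH)2 in MeOH at 25 °C.
- The calcium phenolate adds through C3 to the aldehyde. This gives racemic 1-[2,4-dihydroxy-3-(1-hydroxy-3-methylbut-2-en-1-yl)-5-methoxyphenyl]-2-(4-methoxyphenyl)ethan-1-one F1.
- F1 loses water in the flask to the same o-quinone methide 6, which closes to 7.
- DDQ is then not needed, and isolated 7 goes through the SeO2 half of step 3.

Second, step 3. The Riley oxidation of a chelated ketone may be slow. The chromene also has to survive hot, wet, mildly acidic dioxane that still holds the spent quinone.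
- The fallback changes the order, so that the diketone is in place before any olefin exists and ring closure is the last event. It sets out from 3 and comes back at 8.
- SeO2 in dioxane–H2O at reflux converts 3 into 1-(2,4-dihydroxy-5-methoxyphenyl)-2-(4-methoxyphenyl)ethane-1,2-dione F2.
- Prenylation with 4 and BF3·OEt2 as in step 2 gives 1-[2,4-dihydroxy-5-methoxy-3-(3-methylbut-2-en-1-yl)phenyl]-2-(4-methoxyphenyl)ethane-1,2-dione F3. Ring B is now deactivated by its own carbonyl group, so only C3 of ring A can react.
- DDQ in dry benzene at reflux takes F3 through (6Z)-5-hydroxy-2-methoxy-4-[(4-methoxyphenyl)(oxo)acetyl]-6-(3-methylbut-2-en-1-ylidene)cyclohexa-2,4-dien-1-one F4 to 8.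

Third, step 1. Hot neat BF3·OEt2 may give tar or a stubborn boron chelate with the electron-rich triol ether.
- The fallback is a Houben–Hoesch reaction with a nitrile electrophile at low temperature. It sets out from 1 and comes back at 3.
- Compound 1 and 4-methoxyphenylacetonitrile are treated with ZnCl2 (0.5 equiv) and dry HCl in Et2O at 0 °C.
- This precipitates 1-(2,4-dihydroxy-5-methoxyphenyl)-2-(4-methoxyphenyl)ethan-1-iminium chloride F5, which is filtered off and hydrolysed in boiling water to 3.

**Further compounds**
F1 | step 2 | racemic 1-[2,4-dihydroxy-3-(1-hydroxy-3-methylbut-2-en-1-yl)-5-methoxyphenyl]-2-(4-methoxyphenyl)ethan-1-one | COc1ccc(CC(=O)c2cc(OC)c(O)c(C(O)C=C(C)C)c2O)cc1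
F2 | step 3 | 1-(2,4-dihydroxy-5-methoxyphenyl)-2-(4-methoxyphenyl)ethane-1,2-dione | COc1ccc(C(=O)C(=O)c2cc(OC)c(O)cc2O)cc1
F3 | step 3 | 1-[2,4-dihydroxy-5-methoxy-3-(3-methylbut-2-en-1-yl)phenyl]-2-(4-methoxyphenyl)ethane-1,2-dione | COc1ccc(C(=O)C(=O)c2cc(OC)c(O)c(CC=C(C)C)c2O)cc1
F4 | step 3 | (6Z)-5-hydroxy-2-methoxy-4-[(4-methoxyphenyl)(oxo)acetyl]-6-(3-methylbut-2-en-1-ylidene)cyclohexa-2,4-dien-1-one | COc1ccc(C(=O)C(=O)C2=C(O)/C(=C/C=C(C)C)C(=O)C(OC)=C2)cc1
F5 | step 1 | 1-(2,4-dihydroxy-5-methoxyphenyl)-2-(4-methoxyphenyl)ethan-1-iminium chloride | COc1ccc(CC(=[NH2+])c2cc(OC)c(O)cc2O)cc1.[Cl-]
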